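All runs are simulated from invented constants, and the scatter is random.

The ratio of substrate to free catalyst charged in the grey flask, 200, is the number of turnovers each catalyst must make on average to consume the substrate. The turnover count n used here is substrate lost over catalyst charged.

| setting | grey | ochre | flask |
|---|---|---|---|
| substrate | 0.30 M | 0.30 M | 0.30 M |
| reagent | 0.45 M | 0.90 M | 0.450 M |
| capture agent | 0.015 M | 0.015 M | 0.0150 M |
| free catalyst | 1.5 mM | 1.5 mM | 1.5 mM |
| temperature | −20 °C | −35 °C | −20 °C |
| remark | the very flask that is asked about, followed so far | run made earlier |  |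
| time |  |  | 8.0 min |

- grey (time / min: target / %, substrate / %): 0.500: 1.4, 97.6; 0.833: 4.1, 94.9; 1.33: 6.5, 91.2; 2.00: 8.6, 90.7; 3.00: 10.4, 87.0; 4.00: 11.7, 83.6; 6.00: 9.9, 76.6
- ochre (time / min: target / %, substrate / %): 0.833: 3.6, 98.9; 3.00: 2.5, 96.4; 5.00: 4.6, 94.4; 6.00: 3.8, 94.1; 10.0: 3.8, 90.5; 12.0: 5.2, 87.9; 15.0: 5.2, 90.3

(standard deviation of a reading: 1 percentage point)

- target taken out counts as made
- additions bring no volume worth counting

- elm: change nothing and wait 8.0 min more
- cedar: at 8.0 min add free catalyst, 100% of the amount charged, then wait 8.0 min
- ash: at 8.0 min take out 90% of the target then present, then wait 8.0 min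
- alder: at 8.0 min add reagent, 50.0% of the amount charged, then wait 8.0 min
- maple: at 8.0 min raise the temperature by 10 K, then wait 8.0 min

- target, in percent of the substrate first charged, at 8.0 min
- the option that brings most further target ("none" if no option brings more than 2 percentage points) (elm / cedar / ash / alder / maple / none)
- target present, with what was taken out counted in, in percent of the substrate first charged, after ash
- target present, with what was taken out counted in, in percent of the substrate first charged, after alder

The grey readings put n at 46.8 by 6.00 min. The rate r of that count reads 13.2 min⁻¹ up to 1.33 min but 7.00 min⁻¹ between 4.00 min and 6.00 min, so it falls, with a scatter of 1 percentage point on each reading. Taken as first-order decay of working catalyst, that fall gives a time constant τ of 6.81 min.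

Turn the question round: for the grey flask to consume its substrate on the catalyst charged, the 153 turnovers still owed would need τ near 21.9 min, which is 3.22 times the reading. The turnover budget B, the count so far plus r τ, is 94.5, so B stands below the need.

My own reckoning follows from this. With that τ the working share at 8.0 min is estimated at 30.9%, so cedar would raise working catalyst to 4.24 times its level; target at that time is put between the readings 9.9% and 11.7%. Cedar is my choice.

The forecast gives 8.5% now, ash as best, 14.5% after ash and 6.5% after alder, and says “Cedar and maple are untested or confounded”. The two part on the best option, and the forecast's value for now stands below my range.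

The flask gives 11.1% now and cedar as best, with 8.6 points further against 3 points for ash; ash ends at 14.1%, alder at 4.31%.

    reagent + target → over-reaction product (k = 0.00847 L mol⁻¹ s⁻¹, Ea = 49.0 kJ mol⁻¹)
    reagent + catalyst intermediate A ⇌ catalyst intermediate B (K = 6.01 L mol⁻¹, k = 2.24 L mol⁻¹ s⁻¹, Ea = 40.0 kJ mol⁻¹, ΔH = 21.0 kJ mol⁻¹)
    substrate + free catalyst ⇌ catalyst intermediate A (K = 7.50 L mol⁻¹, k = 2.92 L mol⁻¹ s⁻¹, Ea = 46.0 kJ mol⁻¹, ΔH = −34.0 kJ mol⁻¹)
    catalyst intermediate B + capture agent → trapped intermediate (k = 0.631 L mol⁻¹ s⁻¹, Ea = 36.0 kJ mol⁻¹)
    catalyst intermediate B → free catalyst + target (k = 0.676 s⁻¹, Ea = 70.0 kJ mol⁻¹)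
    (constants at −20 °C)

In the flask, n reaches 76.2 at 80.0 min, below B and the need, with substrate at 61.9%. The neighbouring flask with 0.0060 M of free catalyst needs 50.0 turnovers, below B. At 8.00 min that neighbour has counted 38.1, with substrate at 23.9% and target at 43.7%.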